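## Structural features

The target is a 5,6,7,8-tetrahydro-1H-isochromen-8-one: carbocyclic ring A (C4a, C5, C6, C7, C8, C8a) is fused through the tetrasubstituted C4a=C8a bond to the 1H-pyran ring B (C1, O2, C3, C4). The array O2–C3=C4–C4a=C8a–C8=O is a doubly vinylogous ester, which makes the C5 hydrogens vinylogously acidic. Ring A carries two adjacent stereocentres, C6 (R, secondary carbinol esterified by orsellinic acid) and C7 (R, tertiary carbinol with a methyl group); the two oxygens are cis, and C7–OH/C8=O is an acyloin unit. C3 bears a trans (2S,3R)-3-methyloxiranyl group, a vinyl epoxide whose two stereocentres are too far from C6/C7 for any relay of configuration. The acid part is a 2,6-disubstituted benzoate with two free phenols. Fragile points are the vinyl epoxide (acid, zerovalent palladium, π-acids), the 6-acyloxy group (E1cB loss through C5–H), the α-ketol, and retro-aldol cleavage of C6–C7 in the free diol. The real difficulty is ring A: an alkene with four different carbon substituents in fixed geometry next to a cis-diol that contains a tertiary carbinol. The key step exploits that C8 and the oxygen on C6 are 1,5-related through C8a=C4a–C5: ring A can be traded for a pyranoid lactol (O6–C8) whose open form places an aldehyde carbon C8 beside the ketone carbon C7 for an umpolung C7–C8 bond, while C1–OH and the alkyne carbon C3 are held cis for closure of ring B.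

## Logic of the disconnections

**23 from 21 (through 22).** Cut: the oxirane O–C bond at the methyl-bearing carbon, and formally three O–Si bonds. The epoxide and the phenols are the most fragile groups, so they are stored as a silylated anti-chlorohydrin and as aryl silyl ethers. Gain: no intermediate before the last step contains an epoxide, a free phenol or a vinyl epoxide next to the dienol ether. Demand: ring closure by SN2 with inversion at the chloride carbon, so the chlorohydrin must be anti (1R,2S), and the base must be mild enough to spare the 6-acyloxy group.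

**21 from 17 and 20.** Cut: the ester C(=O)–O6 bond. This is the convergent point for the aromatic part, and only the secondary hydroxyl of 17 can react. Gain: eight carbons and all phenol chemistry are removed from the main line. Demand: acylation of a hindered alcohol by a hindered acyl chloride without an alkoxide base (retro-aldol) and without elimination.

**17 from 15 (through 16), the key disconnection.** Cut: C7–C8 (ring A) and O2–C3 (ring B). In one sentence, the route is the carbene-catalysed benzoin carbocyclisation of the monocyclic keto-lactol 15, which trades its O6–C8 ring bond for the C7–C8 bond of ring A and then closes ring B by 1,6-oxa-Michael addition. Gain: both rings, the acyloin and the C7 stereocentre arise by isomerisation of a monocyclic compound with one ring stereocentre; the C6 oxygen needs no protecting group because it is the lactol oxygen. Demand: acyl-anion reactivity of an enal (not homoenolate or redox reactivity), attack on one face of the C7 ketone, and 6-endo closure at C3.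

**15 from 7 and 11 (through 12, 13, 14).** Cut: C4a–C4, with transposition of oxygen from C4a to C8 and unmasking of the C7 ketone. The vinylogous ester of 7 is a latent (Z)-enal: carbonyl addition at C4a followed by acid moves the oxygen to C8, and the ring fixes the geometry of the tetrasubstituted alkene. Gain: the two halves are joined in one flask and the problem of a stereodefined acyclic tetrasubstituted alkene disappears. Demand: the C7 ketone must stay masked during the addition, and the acid must hydrolyse the ketal without removing the silyl ether or epimerising C6.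

**7 from 5 (through 6).** Cut: C8a–C1 and, before it, C8a–I. The α-carbon of the vinylogous ester is nucleophilic, so it is iodinated and then coupled with a hydroxymethyl donor. Gain: C1 is added to a pyranone that comes from a commercial diene. Demand: the ketal and the C6 centre must survive iodine and palladium.

**5 from 2 and 3 (through 4); 2 from 1.** Cut: O–C8 and C5–C6 (hetero-Diels–Alder). Gain: the ring, the C4a and C8 oxidation levels and the C6 stereocentre come from two achiral small molecules. Demand: catalyst control of the aldehyde face for a hindered α,α-dialkoxy aldehyde; 2 needs a clean partial reduction of 1.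

**11 from 8 (through 9 and 10).** Cut: the bond between the alkyne carbon (later C3) and the carbinol carbon. The chloride-bearing centre comes from the chiral pool and directs the new carbinol centre. Demand: anti (polar Felkin–Anh) addition and no racemisation of 9.

**20 from 18 (through 19).** Cut: O–Si bonds and the C–Cl bond of the acyl chloride. Gain: a neutral route to a phenol-protected acyl donor. Demand: aryl silyl ethers must survive the chlorination.

## Other disconnections considered

**Alternative 1:** (the first that comes to mind, the aromatic azaphilone logic). Cut: the C7–OH bond on an aromatic ring A. Forward key step: hydroxylative dearomatisation of the phenol A1 (from an o-alkynyl benzyl alcohol by cycloisomerisation) to the o-quinol A2 with a copper–sparteine–dioxygen system or a hypervalent iodine reagent. Ground for rejection: A2 is a 6-hydroxycyclohexa-2,4-dienone of the kind that dimerises by [4+2] addition. Oxygen at C6 and hydrogen at C5 would then have to be added across C5=C6, cis to C7–OH, on a planar trienone that already holds the vinyl epoxide, at the cost of at least an epoxidation and a reductive opening. The chosen plan sets C6 before ring A exists and C7 in the ring-forming step.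

**Alternative 2:** Cut: O2–C3 and C4a–C4 on a preformed ring A. Forward key step: 6-endo-dig cyclisation (gold or base) of the ynenone alcohol A3, made by Sonogashira coupling of a ring A enol triflate with the epoxy alkyne. Ground for rejection: ring A with its cis-diol would need its own sequence from a cyclohexane-1,3-dione (regioselective triflation between two unlike carbonyls, hydroxylation, reduction), estimated at five to seven extra steps. The epoxide would also meet zerovalent palladium and a π-acid. The chosen key step passes through the same kind of ynenone (16) but makes ring A in the same operation.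

**Alternative 3:** Cut: C6–C7. Forward key step: catalyst-controlled intramolecular aldol addition of the α-hydroxy ketone of A4 to its aldehyde, stereoconvergent at C7. Ground for rejection: the aldehyde of A4 is β,γ-unsaturated and vinylogous to the ketone, so isomerisation and self-condensation are likely. The donor ketone is deactivated as a doubly vinylogous ester. Both centres, one of them tetrasubstituted, would rest on the catalyst alone, and the product can revert or lose water towards C5. The benzoin closure uses the same ring size but takes its stereocontrol from C6.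

Key step: step 8

Assumption: atom numbers C1–C8a are those of the target skeleton; TBS = tert-butyldimethylsilyl; salen = dianion of N,N'-bis(3,5-di-tert-butylsalicylidene)cyclohexane-1,2-diamine; for the chiral catalysts of steps 2 and 8 the enantiomer whose sense of induction gives the drawn configuration is meant.

## Steps

Step 1
Reactants: 1 methyl 2,2-dimethoxypropanoate
Product: 2 2,2-dimethoxypropanal
Conditions: iBu2AlH (1.05 equiv), CH2Cl2, −78 °C; aq. potassium sodium tartrate
Reagents that add atoms: none
Why: Partial reduction of an α,α-dialkoxy ester; the aluminium hemiacetal is held by the neighbouring methoxy groups and should collapse to the aldehyde only on work-up.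

Step 2
Reactants: 2 2,2-dimethoxypropanal; 3 (E)-1-methoxy-3-(trimethylsilyloxy)buta-1,3-diene
Product: 5 (2R)-2-(1,1-dimethoxyethyl)-2,3-dihydro-4H-pyran-4-one, via silyl enol ether cycloadduct 4 (not isolated)
Conditions: [(1R,2R)-salen]CrBF4 (2 mol%), 4 Å MS, tBuOMe, −30 °C; then CF3CO2H (cat.), CH2Cl2, 0 °C
Reagents that add atoms: none
Why: Catalytic asymmetric hetero-Diels–Alder reaction, then acid-induced loss of methanol and of the silyl group; the chiral Lewis acid selects the aldehyde face and so sets C6 (R), and the aldehyde cannot enolise.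

Step 3
Reactants: 5 (2R)-2-(1,1-dimethoxyethyl)-2,3-dihydro-4H-pyran-4-one
Product: 6 (2R)-2-(1,1-dimethoxyethyl)-5-iodo-2,3-dihydro-4H-pyran-4-one
Conditions: I2 (1.5 equiv), pyridine/CH2Cl2, 0 °C → rt
Reagents that add atoms: iodine, II
Why: α-Iodination of a vinylogous ester at its nucleophilic α-carbon (C8a); the basic medium should keep the ketal intact.

Step 4
Reactants: 6 (2R)-2-(1,1-dimethoxyethyl)-5-iodo-2,3-dihydro-4H-pyran-4-one
Product: 7 (2R)-2-(1,1-dimethoxyethyl)-5-(hydroxymethyl)-2,3-dihydro-4H-pyran-4-one
Conditions: Bu3SnCH2OH (1.3 equiv), Pd(PPh3)4 (5 mol%), dioxane, 90 °C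
Reagents that add atoms: (tributylstannyl)methanol, CCCC[Sn](CCCC)(CCCC)CO
Why: Stille coupling of an α-iodo enone with a hydroxymethyl stannane brings in C1; no stereocentre is involved.

Step 5
Reactants: 8 methyl (2S)-2-chloropropanoate
Product: 10 (3R,4S)-4-chloropent-1-yn-3-ol, via (S)-2-chloropropanal 9 (not isolated)
Conditions: iBu2AlH (1.0 equiv), CH2Cl2, −78 °C; then HC≡CMgBr (1.5 equiv), THF, −78 → −20 °C
Reagents that add atoms: ethynylmagnesium bromide, C#C[Mg]Br
Why: One-pot partial reduction and Grignard addition; the acetylide should add anti to the C–Cl bond (polar Felkin–Anh model) to give the anti chlorohydrin, and the minor syn isomer is to be removed by chromatography here or at 11.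

Step 6
Reactants: 10 (3R,4S)-4-chloropent-1-yn-3-ol
Product: 11 tert-butyl{[(3R,4S)-4-chloropent-1-yn-3-yl]oxy}dimethylsilane
Conditions: TBSOTf (1.2 equiv), 2,6-lutidine, CH2Cl2, −78 → 0 °C
Reagents that add atoms: tert-butyldimethylsilyl triflate, CC(C)(C)[Si](C)(C)OS(=O)(=O)C(F)(F)F
Why: Silylation with a silyl triflate and a hindered pyridine at low temperature should not close the chlorohydrin to the epoxide; the β-chloro propargylic silyl ether is expected to be more acid-stable than an ordinary secondary one.

Step 7
Reactants: 7 (2R)-2-(1,1-dimethoxyethyl)-5-(hydroxymethyl)-2,3-dihydro-4H-pyran-4-one; 11 tert-butyl{[(3R,4S)-4-chloropent-1-yn-3-yl]oxy}dimethylsilane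
Product: 15 1-[(2R)-4-{(3R,4S)-3-[(tert-butyldimethylsilyl)oxy]-4-chloropent-1-yn-1-yl}-6-hydroxy-5-(hydroxymethyl)-3,6-dihydro-2H-pyran-2-yl]ethan-1-one (anomers), via lithium acetylide 12 (not isolated), via tertiary carbinol 13 (not isolated), via ketal lactol 14 (not isolated)
Conditions: 11 (2.5 equiv), n-BuLi (2.4 equiv), THF, −78 °C; 7, −78 → −30 °C; then aq. HCl (1 M)/THF, 0 °C → rt
Reagents that add atoms: water, O
Why: 1,2-Addition of a lithium acetylide to the vinylogous ester carbonyl, then a Stork–Danheiser-type transposition: the enol ether carbinol ionises to an oxocarbenium ion that water captures at C8, and the ketal is hydrolysed in the same medium. The ring fixes the geometry of the C4a=C8a bond and C6 is not touched; early attack of C1–OH on the activated alkyne would only give the ring B-first isomer, which the next step should also convert.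

Step 8
Reactants: 15 1-[(2R)-4-{(3R,4S)-3-[(tert-butyldimethylsilyl)oxy]-4-chloropent-1-yn-1-yl}-6-hydroxy-5-(hydroxymethyl)-3,6-dihydro-2H-pyran-2-yl]ethan-1-one
Product: 17 (6R,7R)-3-{(1R,2S)-1-[(tert-butyldimethylsilyl)oxy]-2-chloropropyl}-6,7-dihydroxy-7-methyl-1,5,6,7-tetrahydro-8H-isochromen-8-one, via monocyclic ketol 16 (not isolated)
Conditions: chiral aminoindanol-derived N-C6F5 triazolium tetrafluoroborate (15 mol%), Et3N (15 mol%), CH2Cl2 (0.02 M), rt; then DBU (20 mol%), 0 °C → rt
Reagents that add atoms: none
Why: The lactol 15 is in equilibrium with its (Z)-hydroxy enynal; the triazolylidene adds to the aldehyde carbon C8 and proton transfer gives the Breslow intermediate, an acyl anion equivalent, so that C8 and the ketone carbon C7, both electrophilic by nature, can be joined. C8 attacks the C7 carbonyl in a 6-exo-trig closure that forms ring A, and loss of the carbene gives the α-ketol 16; the closest known reaction type is the carbene-catalysed intramolecular crossed aldehyde–ketone benzoin reaction that gives six-membered tertiary α-ketols. C7 is controlled by C6: the C6 hydroxyl freed by lactol opening hydrogen-bonds to the ketone oxygen (O–C6–C7=O syn-periplanar) and C8 must arrive from the side of C5, to which it is tethered, which places the new C7–OH cis to C6–OH (7R); the chiral triazolium salt is chosen to reinforce this face. Chemoselectivity rests on the substrate and the catalyst: the homoenolate carbon C4a is fully substituted and could reach C7 only through a four-membered ring, and an electron-poor N-C6F5 triazolium favours acyl-anion over redox pathways. DBU then adds the C1 hydroxyl to the alkyne carbon C3, the δ-position of the new ynenone, in a 6-endo-dig closure of ring B, and the allenolate is protonated at C4 to give the dienol ether. Attack at C4 (5-exo-dig) would be an anti-Michael addition and is not expected. The whole step is an isomerisation in which C6 and the side-chain centres are untouched. The selectivities needed are therefore acyl anion versus homoenolate or redox reactivity, the face of the C7 ketone, and 6-endo versus 5-exo closure.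

Step 9
Reactants: 18 orsellinic acid (2,4-dihydroxy-6-methylbenzoic acid)
Product: 19 tert-butyldimethylsilyl 2,4-bis[(tert-butyldimethylsilyl)oxy]-6-methylbenzoate
Conditions: TBSCl (3.5 equiv), imidazole (7 equiv), DMF, rt
Reagents that add atoms: tert-butyldimethylsilyl chloride, CC(C)(C)[Si](C)(C)Cl
Why: Exhaustive silylation of both phenols and the acid.

Step 10
Reactants: 19 tert-butyldimethylsilyl 2,4-bis[(tert-butyldimethylsilyl)oxy]-6-methylbenzoate
Product: 20 2,4-bis[(tert-butyldimethylsilyl)oxy]-6-methylbenzoyl chloride
Conditions: (COCl)2 (1.2 equiv), DMF (cat.), CH2Cl2, 0 °C → rt; used crude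
Reagents that add atoms: oxalyl chloride, O=C(Cl)C(Cl)=O
Why: Silyl esters are converted into acyl chlorides by the chloroiminium salt from oxalyl chloride and DMF under neutral conditions, which should spare the aryl silyl ethers.

Step 11
Reactants: 17 (6R,7R)-3-{(1R,2S)-1-[(tert-butyldimethylsilyl)oxy]-2-chloropropyl}-6,7-dihydroxy-7-methyl-1,5,6,7-tetrahydro-8H-isochromen-8-one; 20 2,4-bis[(tert-butyldimethylsilyl)oxy]-6-methylbenzoyl chloride
Product: 21 (6R,7R)-3-{(1R,2S)-1-[(tert-butyldimethylsilyl)oxy]-2-chloropropyl}-7-hydroxy-7-methyl-8-oxo-5,6,7,8-tetrahydro-1H-isochromen-6-yl 2,4-bis[(tert-butyldimethylsilyl)oxy]-6-methylbenzoate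
Conditions: 20 (1.5 equiv), pyridine, DMAP (0.3 equiv), CH2Cl2, 0 °C → rt
Reagents that add atoms: none
Why: DMAP-catalysed acylation; only the secondary C6–OH should react, the tertiary C7–OH is too hindered. The electron-rich 2,6-disubstituted acyl chloride is expected to react through its acylpyridinium or acylium ion, and the absence of an alkoxide avoids retro-aldol cleavage.

Step 12
Reactants: 21 (6R,7R)-3-{(1R,2S)-1-[(tert-butyldimethylsilyl)oxy]-2-chloropropyl}-7-hydroxy-7-methyl-8-oxo-5,6,7,8-tetrahydro-1H-isochromen-6-yl 2,4-bis[(tert-butyldimethylsilyl)oxy]-6-methylbenzoate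
Product: 23 (6R,7R)-7-hydroxy-7-methyl-3-[(2S,3R)-3-methyloxiran-2-yl]-8-oxo-5,6,7,8-tetrahydro-1H-isochromen-6-yl 2,4-dihydroxy-6-methylbenzoate (CNP0323247.1), via chlorohydrin ester 22 (not isolated)
Conditions: Bu4NF (4 equiv), THF, 0 °C; pH 7 phosphate buffer
Reagents that add atoms: none
Why: Fluoride removes the three silyl groups, and the side-chain alkoxide displaces the vicinal chloride by SN2 with inversion, so the anti chlorohydrin should give the trans (2S,3R) epoxide. The phenoxides formed first make the ester a poorer leaving group during the short exposure to base.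

## Compound list

1 | methyl 2,2-dimethoxypropanoate | COC(=O)C(C)(OC)OC | starting material
2 | 2,2-dimethoxypropanal | CC(OC)(OC)C=O | intermediate
3 | (E)-1-methoxy-3-(trimethylsilyloxy)buta-1,3-diene | CO/C=C/C(=C)O[Si](C)(C)C | starting material
4 | (2R)-2-(1,1-dimethoxyethyl)-6-methoxy-4-(trimethylsilyloxy)-3,6-dihydro-2H-pyran (either configuration at C6) | CC(OC)(OC)[C@H]1CC(O[Si](C)(C)C)=CC(OC)O1 | intermediate
5 | (2R)-2-(1,1-dimethoxyethyl)-2,3-dihydro-4H-pyran-4-one | CC(OC)(OC)[C@H]1CC(=O)C=CO1 | intermediate
6 | (2R)-2-(1,1-dimethoxyethyl)-5-iodo-2,3-dihydro-4H-pyran-4-one | CC(OC)(OC)[C@H]1CC(=O)C(I)=CO1 | intermediate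
7 | (2R)-2-(1,1-dimethoxyethyl)-5-(hydroxymethyl)-2,3-dihydro-4H-pyran-4-one | CC(OC)(OC)[C@H]1CC(=O)C(CO)=CO1 | intermediate
8 | methyl (2S)-2-chloropropanoate | C[C@H](Cl)C(=O)OC | starting material
9 | (2S)-2-chloropropanal | C[C@H](Cl)C=O | intermediate
10 | (3R,4S)-4-chloropent-1-yn-3-ol | C#C[C@@H](O)[C@H](C)Cl | intermediate
11 | tert-butyl{[(3R,4S)-4-chloropent-1-yn-3-yl]oxy}dimethylsilane | C#C[C@@H](O[Si](C)(C)C(C)(C)C)[C@H](C)Cl | intermediate
12 | {(3R,4S)-3-[(tert-butyldimethylsilyl)oxy]-4-chloropent-1-yn-1-yl}lithium | [Li]C#C[C@@H](O[Si](C)(C)C(C)(C)C)[C@H](C)Cl | intermediate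
13 | (2R)-4-{(3R,4S)-3-[(tert-butyldimethylsilyl)oxy]-4-chloropent-1-yn-1-yl}-2-(1,1-dimethoxyethyl)-5-(hydroxymethyl)-3,4-dihydro-2H-pyran-4-ol (either configuration at C4; present as its lithium alkoxide) | CC(OC)(OC)[C@H]1CC(O)(C#C[C@@H](O[Si](C)(C)C(C)(C)C)[C@H](C)Cl)C(CO)=CO1 | intermediate
14 | (6R)-4-{(3R,4S)-3-[(tert-butyldimethylsilyl)oxy]-4-chloropent-1-yn-1-yl}-6-(1,1-dimethoxyethyl)-3-(hydroxymethyl)-5,6-dihydro-2H-pyran-2-ol (anomers) | CC(OC)(OC)[C@H]1CC(C#C[C@@H](O[Si](C)(C)C(C)(C)C)[C@H](C)Cl)=C(CO)C(O)O1 | intermediate
15 | 1-[(2R)-4-{(3R,4S)-3-[(tert-butyldimethylsilyl)oxy]-4-chloropent-1-yn-1-yl}-6-hydroxy-5-(hydroxymethyl)-3,6-dihydro-2H-pyran-2-yl]ethan-1-one (anomers) | CC(=O)[C@H]1CC(C#C[C@@H](O[Si](C)(C)C(C)(C)C)[C@H](C)Cl)=C(CO)C(O)O1 | intermediate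
16 | (5R,6R)-3-{(3R,4S)-3-[(tert-butyldimethylsilyl)oxy]-4-chloropent-1-yn-1-yl}-5,6-dihydroxy-2-(hydroxymethyl)-6-methylcyclohex-2-en-1-one | O[C@@H]1CC(C#C[C@@H](O[Si](C)(C)C(C)(C)C)[C@H](C)Cl)=C(CO)C(=O)[C@]1(C)O | intermediate
17 | (6R,7R)-3-{(1R,2S)-1-[(tert-butyldimethylsilyl)oxy]-2-chloropropyl}-6,7-dihydroxy-7-methyl-1,5,6,7-tetrahydro-8H-isochromen-8-one | O[C@@H]1CC2=C(COC([C@@H](O[Si](C)(C)C(C)(C)C)[C@H](C)Cl)=C2)C(=O)[C@]1(C)O | intermediate
18 | orsellinic acid (2,4-dihydroxy-6-methylbenzoic acid) | Cc1cc(O)cc(O)c1C(=O)O | starting material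
19 | tert-butyldimethylsilyl 2,4-bis[(tert-butyldimethylsilyl)oxy]-6-methylbenzoate | Cc1cc(O[Si](C)(C)C(C)(C)C)cc(O[Si](C)(C)C(C)(C)C)c1C(=O)O[Si](C)(C)C(C)(C)C | intermediate
20 | 2,4-bis[(tert-butyldimethylsilyl)oxy]-6-methylbenzoyl chloride | Cc1cc(O[Si](C)(C)C(C)(C)C)cc(O[Si](C)(C)C(C)(C)C)c1C(Cl)=O | intermediate
21 | (6R,7R)-3-{(1R,2S)-1-[(tert-butyldimethylsilyl)oxy]-2-chloropropyl}-7-hydroxy-7-methyl-8-oxo-5,6,7,8-tetrahydro-1H-isochromen-6-yl 2,4-bis[(tert-butyldimethylsilyl)oxy]-6-methylbenzoate | Cc1cc(O[Si](C)(C)C(C)(C)C)cc(O[Si](C)(C)C(C)(C)C)c1C(=O)O[C@@H]1CC2=C(COC([C@@H](O[Si](C)(C)C(C)(C)C)[C@H](C)Cl)=C2)C(=O)[C@]1(C)O | intermediate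
22 | (6R,7R)-3-[(1R,2S)-2-chloro-1-hydroxypropyl]-7-hydroxy-7-methyl-8-oxo-5,6,7,8-tetrahydro-1H-isochromen-6-yl 2,4-dihydroxy-6-methylbenzoate | Cc1cc(O)cc(O)c1C(=O)O[C@@H]1CC2=C(COC([C@@H](O)[C@H](C)Cl)=C2)C(=O)[C@]1(C)O | intermediate
23 | (6R,7R)-7-hydroxy-7-methyl-3-[(2S,3R)-3-methyloxiran-2-yl]-8-oxo-5,6,7,8-tetrahydro-1H-isochromen-6-yl 2,4-dihydroxy-6-methylbenzoate | Cc1cc(O)cc(O)c1C(=O)O[C@@H]1CC2=C(COC([C@H]3O[C@@H]3C)=C2)C(=O)[C@]1(C)O | target

## Step count and least certain steps

Total: 12 steps. Longest linear sequence: 8 steps (1, 2, 3, 4, 7, 8, 11, 12).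

**Step 8 (key step).** The acyl anion equivalent may be diverted: protonation at C4a or C3 would give an acyl azolium that the C6 hydroxyl can trap as a lactone (redox lactonisation), or the substrate may rest as its lactol. Facial selectivity at the C7 ketone may be poor, and DBU may start retro-aldol cleavage of the product diol. Fallback, a reductive ketyl coupling in place of the carbene: it sets out from 15. Catalytic DBU in CH2Cl2 first closes ring B on the open enynal form to give 6-{(1R,2S)-1-[(tert-butyldimethylsilyl)oxy]-2-chloropropyl}-4-[(2R)-2-hydroxy-3-oxobutyl]-2H-pyran-3-carbaldehyde F1. SmI2 (THF, −78 °C) then couples aldehyde and ketone through a samarium-chelated ketyl to the 6,7,8-triol F2, where chelation by the C6 oxygen should favour the same cis face at C7. MnO2 (CH2Cl2) oxidises only the allylic C8 carbinol and the route is rejoined at 17.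

**Step 7.** The acid needed for an α-oxygenated dimethyl ketal may also remove the secondary silyl ether or epimerise C6, which becomes α to a ketone; the acetylide may also enolise 7 instead of adding. Fallback, carrying the chlorohydrin unprotected and putting the ester on after the epoxide: it sets out from 7 and 12. After the addition, stronger acid (TsOH, acetone/water, 40 °C) is applied until ketal and silyl ether are both gone, giving the free chlorohydrin keto-lactol F3. The conditions of step 8 should convert it into the bicyclic chlorohydrin triol F4, and K2CO3 in MeOH at 0 °C closes the epoxide to the epoxy diol F5. Acylation with 20 as in step 11 gives the bis-silyl epoxy ester F6, and KF in MeOH (or Bu4NF/AcOH) removes only the two aryl silyl ethers, returning to the route at 23.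

**Step 12.** While the slower desilylation and ring closure finish, base may cause loss of the orsellinate by elimination through C5–H, or phenoxide may open the new vinyl epoxide. Fallback, desilylation separated from ring closure: it sets out from 21. HF·pyridine (THF/pyridine, 0 °C) removes the three silyl groups without base, so that 22 is isolated; K2CO3 (1.1 equiv) in MeOH at 0 °C then closes the epoxide and gives 23. No new compound is needed.

**Step 11.** Both partners are hindered, so acylation may stall, and forcing it may cause elimination of the new acyloxy group. Fallback, activation of the diol instead of the acid: it sets out from 17. Bu2SnO in toluene at reflux with removal of water gives the dibutylstannylene acetal F7, whose secondary tin alkoxide should be acylated by 20 at room temperature while the tertiary oxygen stays on tin; work-up returns the route at 21.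

**Step 2.** Enantioface selection may be poor with the hindered, doubly α-oxygenated aldehyde 2. Fallback, substrate control from the chiral pool: it sets out from 3 and commercial (S)-2-[(tert-butyldimethylsilyl)oxy]propanal. BF3·OEt2 (CH2Cl2, −78 °C, then CF3CO2H) should give the Felkin–Anh (anti) silyl ether pyranone F8; HF·pyridine gives the alcohol F9; DMP periodinane gives the diketone F10, which erases the lactate centre; HC(OMe)3, MeOH and catalytic TsOH form the ketal and return the route at 5.

## Further compounds

F1 | step 8 | 6-{(1R,2S)-1-[(tert-butyldimethylsilyl)oxy]-2-chloropropyl}-4-[(2R)-2-hydroxy-3-oxobutyl]-2H-pyran-3-carbaldehyde | CC(=O)[C@H](O)CC1=C(C=O)COC([C@@H](O[Si](C)(C)C(C)(C)C)[C@H](C)Cl)=C1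
F2 | step 8 | (6R,7R)-3-{(1R,2S)-1-[(tert-butyldimethylsilyl)oxy]-2-chloropropyl}-7-methyl-5,6,7,8-tetrahydro-1H-isochromene-6,7,8-triol (either configuration at C8) | O[C@@H]1CC2=C(COC([C@@H](O[Si](C)(C)C(C)(C)C)[C@H](C)Cl)=C2)C(O)[C@]1(C)O
F3 | step 7 | 1-[(2R)-4-[(3R,4S)-4-chloro-3-hydroxypent-1-yn-1-yl]-6-hydroxy-5-(hydroxymethyl)-3,6-dihydro-2H-pyran-2-yl]ethan-1-one | CC(=O)[C@H]1CC(C#C[C@@H](O)[C@H](C)Cl)=C(CO)C(O)O1
F4 | step 7 | (6R,7R)-3-[(1R,2S)-2-chloro-1-hydroxypropyl]-6,7-dihydroxy-7-methyl-1,5,6,7-tetrahydro-8H-isochromen-8-one | O[C@@H]1CC2=C(COC([C@@H](O)[C@H](C)Cl)=C2)C(=O)[C@]1(C)O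
F5 | step 7 | (6R,7R)-6,7-dihydroxy-7-methyl-3-[(2S,3R)-3-methyloxiran-2-yl]-1,5,6,7-tetrahydro-8H-isochromen-8-one | O[C@@H]1CC2=C(COC([C@H]3O[C@@H]3C)=C2)C(=O)[C@]1(C)O
F6 | step 7 | (6R,7R)-7-hydroxy-7-methyl-3-[(2S,3R)-3-methyloxiran-2-yl]-8-oxo-5,6,7,8-tetrahydro-1H-isochromen-6-yl 2,4-bis[(tert-butyldimethylsilyl)oxy]-6-methylbenzoate | Cc1cc(O[Si](C)(C)C(C)(C)C)cc(O[Si](C)(C)C(C)(C)C)c1C(=O)O[C@@H]1CC2=C(COC([C@H]3O[C@@H]3C)=C2)C(=O)[C@]1(C)O
F0 | step 12 | none | none
F7 | step 11 | dibutylstannylene acetal of 17 (tin bridging O6 and O7) | CCCC[Sn]3(CCCC)O[C@@H]1CC2=C(COC([C@@H](O[Si](C)(C)C(C)(C)C)[C@H](C)Cl)=C2)C(=O)[C@]1(C)O3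
F8 | step 2 | (2R)-2-{(1S)-1-[(tert-butyldimethylsilyl)oxy]ethyl}-2,3-dihydro-4H-pyran-4-one | C[C@H](O[Si](C)(C)C(C)(C)C)[C@H]1CC(=O)C=CO1
F9 | step 2 | (2R)-2-[(1S)-1-hydroxyethyl]-2,3-dihydro-4H-pyran-4-one | C[C@H](O)[C@H]1CC(=O)C=CO1
F10 | step 2 | (2R)-2-acetyl-2,3-dihydro-4H-pyran-4-one | CC(=O)[C@H]1CC(=O)C=CO1
A1 | alternative 1 | 7-methyl-3-[(2S,3R)-3-methyloxiran-2-yl]-1H-isochromen-8-ol | Cc1ccc2C=C(OCc2c1O)[C@H]3O[C@@H]3C
A2 | alternative 1 | (7R)-7-hydroxy-7-methyl-3-[(2S,3R)-3-methyloxiran-2-yl]-1H-isochromen-8(7H)-one | C[C@@]1(O)C=CC2=C(COC([C@H]3O[C@@H]3C)=C2)C1=O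
A3 | alternative 2 | (5R,6R)-5,6-dihydroxy-2-(hydroxymethyl)-6-methyl-3-{[(2R,3R)-3-methyloxiran-2-yl]ethynyl}cyclohex-2-en-1-one | O[C@@H]1CC(C#C[C@H]2O[C@@H]2C)=C(CO)C(=O)[C@]1(C)O
A4 | alternative 3 | 2-hydroxy-1-{6-[(2S,3R)-3-methyloxiran-2-yl]-4-(2-oxoethyl)-2H-pyran-3-yl}propan-1-one (racemic at the carbinol) | CC(O)C(=O)C1=C(CC=O)C=C(OC1)[C@H]2O[C@@H]2C
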